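## Structural features

The target is an ent-labdane: a trans-fused decalin (ring A = C1–C5, C10; ring B = C5–C10) with a trisubstituted C7=C8 alkene carrying the C17 methyl group and, at C9, an equatorial chain C11–C16 that ends in an (E)-3-methyl-2-enoic acid. Five stereocentres are contiguous along C3–C4–C5–C10–C9: the axial C3 hydroxyl, quaternary C4 (equatorial C18 methyl, axial C19 acetoxymethyl), C5–H, quaternary C10 (axial C20 methyl) and C9–H. C19 and C20 are 1,3-diaxial on one face, and O3 stands trans-diaxial to C19, so the 3,19-diol of the decalin cannot be spanned by a cyclic protecting group. The fragile groups are the primary acetate next to a free secondary alcohol and a free acid (no hydrolysis, hydride or organometallic step may follow acetylation), the C7=C8 alkene (migration under strong acid) and the alkene geometry at C13. The real difficulty is the pair of quaternary carbons C4 and C10 on either side of C5, above all C10 with its methyl trans to H5 and next to C9; C9 itself can be corrected by epimerisation, but only while C8 is a ketone. The key step reads C20–C10–C9 with C8 at the ketone level as a cyclopropane C9–C10–C20 in ring B conjugated to a C8 carbonyl. A carbene at C9, tethered to C5, closes ring B onto the exocyclic C10=C20 alkene of ring A; because the tether takes the equatorial site at C10, C20 is forced into the hindered axial one.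

## Logic of the disconnections

39 to 38: the O19–acyl bond is cut last, because the acetate would not survive the hydride, enolate and organometallic steps. This removes the only base-labile group. The forward step must acylate the primary C19 hydroxyl and leave the hindered axial C3 hydroxyl alone.

38 to 36: the C13–C16 and C14–C15 bonds are cut, which turns the (E)-enoic acid into a terminal alkyne C13≡C14. The geometry problem becomes a syn-carbometalation. The forward step must add methyl to C13 and the metal to C14 on the same side, carboxylate with retention, and tolerate two free hydroxyls.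

36 to 35 to 34: the C3–H bond is cut (C3 back to a ketone), then the C3 ketal and the C19 silyl ether are restored. C3 is deliberately carried as a ketal through the middle of the route (see 24 to 23), so one stereocentre disappears from all intermediates between 16 and 34. The forward reduction must deliver hydride to the C3 face that carries C19, so that the hydroxyl ends axial and trans to C19.

34 to 33 to 32 to 30: C13–C14 is cut (one-carbon homologation of a C13 aldehyde), then C13–O, back to a terminal alkene. The chain then starts from an allyl group, the most dependable carbon electrophile for the hindered C9 enolate. The hydroboration must take the monosubstituted alkene and spare C7=C8.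

30 to 29 to 27: the C8–C17 bond is cut to the C8 enol triflate and then to the C8 ketone. Alkene and methyl group both come from the carbonyl that the key sequence leaves behind. The triflate must sit on C8 with the double bond toward C7 (a triflate on C7 would put the methyl on the wrong carbon), so enolisation must go to C7 and not to C9.

27 to 26 to 24: the C9–C11 bond is cut and the C9–C20 bond is re-formed. Reductive opening of the cyclopropyl ketone gives the C20 methyl and a regiodefined C8/C9 enolate in one event, so no separate regiocontrol at C9 is needed. The forward steps need cleavage of the exocyclic C9–C20 bond and not the ring bond C9–C10, C-allylation with 8, and equilibration of C9 to the equatorial epimer.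

24 to 23 (key): the C9–C10 and C9–C20 bonds are cut. This removes ring B, the three-membered ring and the quaternary centre C10 at once and leaves a monocyclic ring A with two stereocentres. The carbene must add to the alkene face cis to H5. With a silyl ether at C3 the two chairs of ring A would be close in energy, and the chair with an axial C5 arm leads to the cis-fused isomer. The precursor is therefore redesigned: C3 is a dioxolane in 23, so any axial substituent at C5 meets a 1,3-diaxial ketal oxygen and the arm is held equatorial. The same chair puts the C19 silyloxymethyl group axial over the other alkene face. A cyclic protecting group across O3 and O19 is excluded, since it would hold them gauche and force the arm axial.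

23 to 20 to 18 to 16: C8–C9 is cut (the diazo carbon comes from 21), then C8 is taken back to the terminal carbon of an allyl group. Only anti-Markovnikov hydration and oxidation are needed. The hydroboration must distinguish the monosubstituted alkene from the exocyclic methylene.

16 to 15 to 14 to 13: the ketal is taken back to the ketone and to the C3 alcohol, and the O19–Si bond is cut. The C3 carbinol from the start of the route has by then done its work as control element. The forward steps need silylation of the primary hydroxyl only and a ketalisation that leaves the exocyclic alkene in place.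

13 to 11 to 10: C19–O is cut back to C19–Si and C10=C20 back to the C10 ketone. The hydroxymethyl group thus comes from a silylmethyl nucleophile. The methylenation must be neither basic (C5 is epimerisable next to the ketone) nor strongly Lewis acidic (the alkoxysilane and the silyl ether must survive), and the C–Si oxidation must proceed with retention.

10 to 6, 7 and 8: the C4–C19 and C5–C6 bonds are cut in a conjugate addition and enolate alkylation. Quaternary C4 and C5 are set in one operation from a flat enone. The addition must come anti to the C3 silyloxy group and the allylation trans to it.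

6 to 5 to 4 to 2 to 1: the C3–O bond is cut back to the γ-position of 1. Oxygen enters by deconjugative ketalisation and epoxidation, and the single enantiomer comes from an enzymatic resolution of 4. This one stereocentre controls C4 and C5 and is replaced at the end by a substrate-directed reduction.

## Other disconnections considered

Alternative 1: The cut is C5–C10 and C8–C9. The forward key step is an intramolecular Diels–Alder reaction of the acyclic trienal A2 (thermal or with Me2AlCl), to give the trans-fused octalin aldehyde A1.
- In its favour: both carbocycles and the centres C5, C9 and C10 arise in one step. The C17 methyl and C11 (as the aldehyde) are already in place, and the C7 silyl enol ether is a direct handle for the C7=C8 alkene. In ring construction this is more step-economic than the chosen plan and it is the better of the two on that point.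
- Against it here: the acetonide of A1 can only bridge O3 and O19 when they are cis, so A1 carries C3 in the configuration opposite to the target. Acetylation at C19, oxidation at C3 and an axial-selective reduction would have to follow. The quaternary C4 and the C3 carbinol of A2 must be made enantioselectively in an acyclic setting. The dienophile carbon C10 is β,β-disubstituted and therefore sluggish, and the Lewis acid endangers the silyl enol ether and the acetonide.
- Comparison: both plans rely on substrate control. Alternative 1 stakes the facial and endo/exo selectivity on one concerted step with a flexible tether, whereas the chosen plan spreads control over ring-based steps. Overall length should be similar once the C3 correction and the synthesis of A2 are counted.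

Alternative 2: The cut is C9–C10. The forward key step has zerovalent palladium (Pd2(dba)3 with a chiral bisphosphine) ionise the racemic allylic carbonate A4; the para carbon of the phenoxide attacks the π-allyl terminus C9 to give the dienone A3.
- In its favour: the absolute configuration at C9 and C10 comes from a catalyst and not from a resolution. The aromatic precursor is flat and short to make, and the C7=C8 alkene with C17 is present from the outset. On these three points it is the better plan.
- Against it here: all three π-allyl carbons lie inside the ring that closes, and the nucleophile must reach the terminus anti to the metal. This endo mode is geometrically strained and much less established than exo closures. After the key step ring A still needs C4 methylation, ester reduction, saturation of C1=C2, setting of H5 and reduction at C3. Reductive methylation of the enone ester would plausibly set C4 and C5 correctly in one step, which is a point of equality with the chosen plan.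
- Comparison: the route to the decalin is shorter, but the risk is concentrated in a closure without close analogy. The side chain at C9 starts from C11 only, so the late chain work is equal in both plans.

Alternative 3: The cut is C4–C5 and C1–C10. The forward key step is an enantioselective Diels–Alder reaction of the silyloxydiene ester A6 with the enynal A7, promoted by a protonated oxazaborolidine triflimide, to give the cyclohexene A5.
- In its favour: it is catalytic, enantioselective and convergent from two small achiral pieces. It sets the hardest centre, quaternary C10, together with C5 in the first ring-forming step. The regiochemistry matches the polarisation of both partners, and the E geometry of A7 translates into the correct C5/C10 relationship. In the early creation of C10 it is the better plan.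
- Against it here: ring B, quaternary C4, the C3 carbinol and the whole C9 chain remain to be built. The alkyne–aldehyde closure that would make ring B leaves oxygen at C9 that must be exchanged for carbon. The ester-bearing diene terminus is deactivated.
- Comparison: the chosen plan needs a resolution and more steps to reach C10 but closes ring B and creates C10 in a single event with the C8 ketone placed for the alkene and the C9 enolate. The total count should be comparable, with the risk shifted from C10 to C4 and C9.

Key step: step 14

Remark on the chemistry: labdane numbering is used for all intermediates; α is the face of C19 and C20, β the face of H5, H9 and the 3-hydroxyl; the target is taken as the (3S,4R,5S,9R,10S,13E) isomer with an axial 3-hydroxyl trans to C19.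

## Route

Step 1
Reactants: 1 3-methylcyclohex-2-en-1-one
Product: 2 7-methyl-1,4-dioxaspiro[4.5]dec-7-ene
Conditions: HOCH2CH2OH, p-TsOH (cat.), toluene, reflux, Dean–Stark
Reagents that add atoms: ethylene glycol OCCO
Why: Deconjugative ketalisation: the acid-catalysed reaction passes through the dienol ether and should give mainly the β,γ-unsaturated ketal, which moves the nucleophilic alkene onto the carbon that must receive oxygen (future C3).

Step 2
Reactants: 2 7-methyl-1,4-dioxaspiro[4.5]dec-7-ene
Product: 4 rac-4-hydroxy-3-methylcyclohex-2-en-1-one, via epoxy ketal 3 (not isolated)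
Conditions: mCPBA, NaHCO3, CH2Cl2, 0 °C; then 1 M HCl, THF, rt
Reagents that add atoms: mCPBA OOC(=O)c1cccc(Cl)c1; water O
Why: Prilezhaev epoxidation of the electron-rich trisubstituted alkene, then ketal hydrolysis and β-elimination of the epoxide oxygen from the β,γ-epoxy ketone should restore the enone with the hydroxyl at the γ-carbon.

Step 3
Reactants: 4 rac-4-hydroxy-3-methylcyclohex-2-en-1-one
Product: 5 (S)-4-hydroxy-3-methylcyclohex-2-en-1-one
Conditions: Burkholderia cepacia lipase (Amano PS), vinyl acetate, t-BuOMe, 30 °C, stopped just past half conversion
Reagents that add atoms: none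
Why: Lipase-catalysed kinetic resolution by transesterification; by the Kazlauskas rule the (R)-alcohol (large group = the methyl-bearing alkene carbon) should be acetylated, so the unreacted (S)-alcohol, which has the future C3 configuration, is recovered by chromatography.

Step 4
Reactants: 5 (S)-4-hydroxy-3-methylcyclohex-2-en-1-one
Product: 6 (S)-3-methyl-4-(triethylsilyloxy)cyclohex-2-en-1-one
Conditions: Et3SiCl, imidazole, CH2Cl2, 0 °C
Reagents that add atoms: chlorotriethylsilane CC[Si](Cl)(CC)CC
Why: Standard silylation; the silyl ether is large enough to direct the next step and is removed by fluoride in step 7.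

Step 5
Reactants: 6 (S)-3-methyl-4-(triethylsilyloxy)cyclohex-2-en-1-one; 7 (chloromethyl)(isopropoxy)dimethylsilane; 8 allyl bromide
Product: 10 5α-allyl-4α-[(isopropoxydimethylsilyl)methyl]-4β-methyl-3β-(triethylsilyloxy)cyclohexan-10-one (labdane numbering), via magnesium enolate 9 (not isolated)
Conditions: 7, Mg, THF, rt; then CuI (20 mol%), 6, THF, −78 → −30 °C; then 8, DMPU, −30 °C → rt
Reagents that add atoms: 7 (chloromethyl)(isopropoxy)dimethylsilane CC(C)O[Si](C)(C)CCl; 8 allyl bromide C=CCBr
Why: Copper-catalysed conjugate addition of the silylmethyl Grignard reagent (a hydroxymethyl anion equivalent) should occur anti to the C3 silyloxy group and set quaternary C4. Axial allylation of the enolate is expected through the half-chair with equatorial silyloxy group, anti to the pseudoaxial C4 methyl and free of a 1,3-diaxial contact with O3, which puts the allyl group cis to C19 (conjugate addition–enolate alkylation).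

Step 6
Reactants: 10 ring A ketone from step 5
Product: 11 5α-allyl-4α-[(isopropoxydimethylsilyl)methyl]-4β-methyl-10-methylidene-3β-(triethylsilyloxy)cyclohexane (labdane numbering)
Conditions: Cp2TiMe2 (2.5 equiv), toluene/THF, 65 °C, dark
Reagents that add atoms: dimethyltitanocene C[Ti](C)(C1C=CC=C1)C1C=CC=C1
Why: Petasis olefination: thermal loss of methane from Cp2TiMe2 gives the titanocene methylidene Cp2Ti=CH2, which converts the enolisable C10 ketone into the exocyclic alkene through an oxatitanacyclobutane. The medium contains neither base nor a Lewis-acidic aluminium species, so C5 cannot epimerise and both Si–O bonds are spared; C5 is fixed from here on.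

Step 7
Reactants: 11 methylidene compound from step 6
Product: 13 5α-allyl-4α-(hydroxymethyl)-4β-methyl-10-methylidenecyclohexan-3β-ol (labdane numbering), via fluorosilane alcohol 12 (not isolated)
Conditions: TBAF, THF, rt; then KHCO3, 30% H2O2, MeOH, 40 °C
Reagents that add atoms: hydrogen peroxide OO
Why: Fluoride cleaves the triethylsilyl ether and converts the isopropoxysilane into a fluorosilane, which peroxide oxidises with retention at carbon (Tamao oxidation) to the C19 alcohol; isolated alkenes are inert to basic H2O2.

Step 8
Reactants: 13 diol from step 7
Product: 14 4α-[(tert-butyldimethylsilyloxy)methyl]-5α-allyl-4β-methyl-10-methylidenecyclohexan-3β-ol (labdane numbering)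
Conditions: t-BuMe2SiCl (1.05 equiv), imidazole, CH2Cl2, −10 °C
Reagents that add atoms: tert-butyldimethylsilyl chloride CC(C)(C)[Si](C)(C)Cl
Why: Silylation is much faster at the primary hydroxyl than at the secondary one flanked by quaternary C4 (selective protection).

Step 9
Reactants: 14 mono-silyl ether from step 8
Product: 15 4α-[(tert-butyldimethylsilyloxy)methyl]-5α-allyl-4β-methyl-10-methylidenecyclohexan-3-one (labdane numbering)
Conditions: Dess–Martin periodinane, NaHCO3, CH2Cl2, rt
Reagents that add atoms: none
Why: Mild oxidation of the hindered secondary alcohol; the α-carbon C4 is quaternary, so the β-silyloxy ketone cannot eliminate.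

Step 10
Reactants: 15 ketone from step 9
Product: 16 3,3-ethylenedioxy ketal of 15
Conditions: Me3SiOCH2CH2OSiMe3, Me3SiOTf (cat.), CH2Cl2, −78 → −20 °C; pyridine quench
Reagents that add atoms: 1,2-bis(trimethylsilyloxy)ethane C[Si](C)(C)OCCO[Si](C)(C)C
Why: Aprotic silyl-transfer ketalisation at low temperature should spare the exocyclic alkene and the silyl ether; the dioxolane is the conformational lock for step 14 and removes C3 as a stereocentre until step 23.

Step 11
Reactants: 16 ketal from step 10
Product: 18 5α-(3-hydroxypropyl) analogue of 16, via dialkylborane adduct 17 (not isolated)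
Conditions: (Me2CHCHMe)2BH (from BH3·SMe2 and 2-methylbut-2-ene), THF, 0 °C; then NaOH, H2O2, 0 °C → rt
Reagents that add atoms: hydrogen peroxide OO
Why: Anti-Markovnikov hydroboration–oxidation; the bulky dialkylborane reacts much faster with the monosubstituted allyl terminus than with the 1,1-disubstituted exocyclic alkene next to tertiary C5.

Step 12
Reactants: 18 primary alcohol from step 11
Product: 20 5α-(2-carboxyethyl) analogue of 16, via aldehyde 19 (not isolated)
Conditions: TEMPO (cat.), PhI(OAc)2, MeCN/pH 7 buffer, rt
Reagents that add atoms: water O
Why: Oxoammonium oxidation of the primary alcohol to the aldehyde and, through its hydrate, to the acid; the near-neutral medium suits the ketal, the silyl ether and the alkene.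

Step 13
Reactants: 20 acid from step 12; 21 (trimethylsilyl)diazomethane
Product: 23 5α-(4-diazo-3-oxobutyl) analogue of 16 (diazoketone), via mixed anhydride 22 (not isolated)
Conditions: i-BuOCOCl, N-methylmorpholine, THF, −20 °C; then 21, MeCN, 0 °C → rt
Reagents that add atoms: 21 (trimethylsilyl)diazomethane C[Si](C)(C)C=[N+]=[N-]
Why: Acylation of the diazoalkane by the mixed carbonic anhydride (first stage of an Arndt–Eistert sequence) with loss of the silyl group gives the diazomethyl ketone without exposing the ketal to HCl.

Step 14
Reactants: 23 diazoketone from step 13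
Product: 24 tricyclic cyclopropyl ketone (trans-fused rings A and B; C9–C10–C20 cyclopropane with C20 α; C8 ketone; C3 dioxolane; 19-OSiMe2t-Bu)
Conditions: Rh2(OAc)4 (1 mol%), CH2Cl2, rt, slow addition of 23 at high dilution
Reagents that add atoms: none
Why: Divalent rhodium extrudes nitrogen from the diazoketone to give an electrophilic keto-carbenoid at C9, which adds in a concerted, asynchronous [2+1] fashion to the exocyclic C10=C20 alkene. The closest known reaction type is the intramolecular cyclopropanation of α-diazoketones with tethered alkenes to bicyclo[4.1.0]heptan-2-ones. Ring B closes as a six-membered ring by C9–C10 bond formation at the internal alkene carbon through a chair-like arrangement with the C5 arm equatorial; the three-membered ring closes by the C9–C20 bond of the same event. C10 is controlled by C5 and the ring A chair: the C3 ketal places an oxygen 1,3-diaxial to any axial C5 substituent, so the arm stays equatorial and C9 can only arrive from the equatorial direction, on the face of H5, which leaves C20 axial and trans to H5. The other face is covered in addition by the axial C19 silyloxymethyl group. C9 follows from C10, because a cyclopropane can only be cis-fused to ring B. The step needs chemoselectivity for the alkene over insertion into the tertiary allylic C5–H bond and over carbene dimerisation; the proximity and electron-rich character of the 1,1-disubstituted alkene and the slow addition should secure this. If C–H insertion intrudes, the less electrophilic dirhodium tetracaprolactamate Rh2(cap)4 would be the first adjustment.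

Step 15
Reactants: 24 cyclopropyl ketone from step 14; 8 allyl bromide
Product: 26 9β-allyl-10-methyl-8-ketone (axial allyl; C3 dioxolane; 19-OSiMe2t-Bu), via lithium enolate 25 (not isolated)
Conditions: Li, t-BuOH (1 equiv), NH3(l)/THF, −78 °C; isoprene; then 8, −78 → −33 °C; NH4Cl
Reagents that add atoms: 8 allyl bromide C=CCBr
Why: Dissolving-metal reduction cleaves the cyclopropane bond that overlaps best with the carbonyl π system, the exocyclic C9–C20 bond, so C20 becomes the C10 methyl and a regiodefined C8/C9 lithium enolate remains (reductive opening of a cyclopropyl ketone). Allylation of this enolate should occur axially, anti to the axial C10 methyl (reductive alkylation).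

Step 16
Reactants: 26 9β-allyl ketone from step 15
Product: 27 9α-allyl-10-methyl-8-ketone (equatorial allyl)
Conditions: NaOMe, MeOH, rt
Reagents that add atoms: none
Why: Base-mediated epimerisation α to the ketone should move the allyl group from the axial site, where it is syn-axial to H5 and H7, to the equatorial site, which is the C9 configuration of the target.

Step 17
Reactants: 27 9α-allyl ketone from step 16
Product: 29 C8 enol triflate with C7=C8 double bond, via potassium enolate 28 (not isolated)
Conditions: KN(SiMe3)2, THF, −78 °C; then PhNTf2, −78 → 0 °C
Reagents that add atoms: N-phenylbis(trifluoromethanesulfonimide) O=S(=O)(N(c1ccccc1)S(=O)(=O)C(F)(F)F)C(F)(F)F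
Why: Kinetic deprotonation by the bulky amide takes the C7 methylene and not the hindered C9 methine next to quaternary C10; O-sulfonylation fixes the C7=C8 regiochemistry and leaves C9 untouched.

Step 18
Reactants: 29 enol triflate from step 17
Product: 30 9α-allyl-8-methyl-Δ7 decalin (C3 dioxolane; 19-OSiMe2t-Bu)
Conditions: MeMgBr, Fe(acac)3 (10 mol%), THF/NMP, −20 → 0 °C
Reagents that add atoms: methylmagnesium bromide C[Mg]Br
Why: Iron-catalysed cross-coupling of the alkenyl triflate with the methyl Grignard reagent (Kumada-type coupling) installs C17 on C8; ketal, silyl ether and the terminal alkene are inert.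

Step 19
Reactants: 30 diene from step 18
Product: 32 9α-(3-hydroxypropyl) compound (C13 alcohol), via B-alkyl-9-BBN adduct 31 (not isolated)
Conditions: 9-BBN, THF, 0 °C → rt; then NaOH, H2O2
Reagents that add atoms: hydrogen peroxide OO
Why: Hydroboration–oxidation; 9-BBN takes the monosubstituted alkene at its terminus and leaves the trisubstituted C7=C8 alkene alone.

Step 20
Reactants: 32 alcohol from step 19
Product: 33 C13 aldehyde
Conditions: Dess–Martin periodinane, NaHCO3, CH2Cl2, rt
Reagents that add atoms: none
Why: Mild, buffered oxidation of the primary alcohol without touching the ketal or the alkene.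

Step 21
Reactants: 33 aldehyde from step 20
Product: 34 terminal alkyne (9α-but-3-ynyl; C13≡C14)
Conditions: MeCOC(N2)P(O)(OMe)2, K2CO3, MeOH, 0 °C → rt
Reagents that add atoms: dimethyl (1-diazo-2-oxopropyl)phosphonate COP(=O)(OC)C(=[N+]=[N-])C(C)=O
Why: Seyferth–Gilbert homologation in the Ohira–Bestmann variant adds C14; the aldehyde has no stereocentre at its α-carbon and the conditions spare the silyl ether and the ketal.

Step 22
Reactants: 34 alkyne from step 21
Product: 35 19-hydroxy-3-ketone (9α-but-3-ynyl-8-methyl-Δ7 decalin)
Conditions: 2 M HCl, THF/MeOH, rt
Reagents that add atoms: water O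
Why: Aqueous acid hydrolyses the dioxolane and the primary silyl ether in one operation; the β-hydroxy ketone cannot dehydrate because C4 is quaternary.

Step 23
Reactants: 35 hydroxy ketone from step 22
Product: 36 3β,19-diol (9α-but-3-ynyl-8-methyl-Δ7 decalin)
Conditions: Me4NBH(OAc)3, MeCN/AcOH, −20 °C → rt
Reagents that add atoms: none
Why: Hydroxyl-directed reduction of a β-hydroxy ketone (Evans–Saksena type): the borohydride bound to the axial C19–O delivers hydride intramolecularly to the C3 face that carries C19, so the new hydroxyl ends axial and trans to C19. The acidic medium avoids the alkoxide that could trigger a retro-aldol loss of C19.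

Step 24
Reactants: 36 diol alkyne from step 23
Product: 38 (3S,4R,5S,9R,10S,13E)-3,19-dihydroxylabda-7,13-dien-15-oic acid, via alkenylalane 37 (not isolated)
Conditions: Me3Al (excess), Cp2ZrCl2, CH2Cl2, 0 °C → rt; volatiles removed; n-BuLi, THF/hexane, −78 °C; CO2, −78 °C → rt; 1 M HCl
Reagents that add atoms: trimethylaluminium C[Al](C)C; carbon dioxide O=C=O
Why: Zirconium-catalysed syn-carboalumination (Negishi) adds methyl to C13 and aluminium to C14 on the same side; the two hydroxyls are carried as aluminium alkoxides. The derived alanate is carboxylated with retention, which fixes the 13E geometry.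

Step 25
Reactants: 38 dihydroxy acid from step 24
Product: 39 (3S,4R,5S,9R,10S,13E)-19-acetoxy-3-hydroxylabda-7,13-dien-15-oic acid
Conditions: Ac2O, pyridine, CH2Cl2, 0 °C; then aq NaHCO3
Reagents that add atoms: acetic anhydride CC(=O)OC(C)=O
Why: Without an acyl-transfer catalyst the primary C19 hydroxyl is acetylated much faster than the axial C3 hydroxyl next to quaternary C4; any mixed anhydride at C15 is hydrolysed in the work-up, and acyl migration to O3 is blocked by the trans-diaxial geometry.

## Compound list

1 | 3-methylcyclohex-2-en-1-one | CC1=CC(=O)CCC1 | starting material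
2 | 7-methyl-1,4-dioxaspiro[4.5]dec-7-ene | CC1=CCCC2(C1)OCCO2 | intermediate
3 | rac-7,8-epoxy-7-methyl-1,4-dioxaspiro[4.5]decane (not isolated) | CC12CC3(CCC1O2)OCCO3 | intermediate
4 | rac-4-hydroxy-3-methylcyclohex-2-en-1-one | CC1=CC(=O)CCC1O | intermediate
5 | (S)-4-hydroxy-3-methylcyclohex-2-en-1-one | CC1=CC(=O)CC[C@@H]1O | intermediate
6 | (S)-3-methyl-4-(triethylsilyloxy)cyclohex-2-en-1-one | CC1=CC(=O)CC[C@@H]1O[Si](CC)(CC)CC | intermediate
7 | (chloromethyl)(isopropoxy)dimethylsilane | CC(C)O[Si](C)(C)CCl | starting material
8 | allyl bromide | C=CCBr | starting material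
9 | chloromagnesium enolate after conjugate addition (not isolated) | CC(C)O[Si](C)(C)C[C@@]1(C)C=C(O[Mg]Cl)CC[C@@H]1O[Si](CC)(CC)CC | intermediate
10 | 5α-allyl-4α-[(isopropoxydimethylsilyl)methyl]-4β-methyl-3β-(triethylsilyloxy)cyclohexan-10-one (labdane numbering) | CC(C)O[Si](C)(C)C[C@@]1(C)[C@@H](CC=C)C(=O)CC[C@@H]1O[Si](CC)(CC)CC | intermediate
11 | 10-methylidene analogue of 10 | CC(C)O[Si](C)(C)C[C@@]1(C)[C@@H](CC=C)C(=C)CC[C@@H]1O[Si](CC)(CC)CC | intermediate
12 | 3β-hydroxy-4α-[(fluorodimethylsilyl)methyl] compound (not isolated) | C[Si](C)(F)C[C@@]1(C)[C@@H](CC=C)C(=C)CC[C@@H]1O | intermediate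
13 | 5α-allyl-4α-(hydroxymethyl)-4β-methyl-10-methylidenecyclohexan-3β-ol | OC[C@@]1(C)[C@@H](CC=C)C(=C)CC[C@@H]1O | intermediate
14 | 19-O-(tert-butyldimethylsilyl) ether of 13 | CC(C)(C)[Si](C)(C)OC[C@@]1(C)[C@@H](CC=C)C(=C)CC[C@@H]1O | intermediate
15 | 3-ketone from 14 | CC(C)(C)[Si](C)(C)OC[C@@]1(C)[C@@H](CC=C)C(=C)CCC1=O | intermediate
16 | 3,3-ethylenedioxy ketal of 15 | CC(C)(C)[Si](C)(C)OC[C@@]1(C)[C@@H](CC=C)C(=C)CCC12OCCO2 | intermediate
17 | C8 bis(3-methylbutan-2-yl)borane adduct of 16 (not isolated) | CC(C)(C)[Si](C)(C)OC[C@@]1(C)[C@@H](CCCB(C(C)C(C)C)C(C)C(C)C)C(=C)CCC12OCCO2 | intermediate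
18 | 5α-(3-hydroxypropyl) ketal | CC(C)(C)[Si](C)(C)OC[C@@]1(C)[C@@H](CCCO)C(=C)CCC12OCCO2 | intermediate
19 | 5α-(3-oxopropyl) ketal (not isolated) | CC(C)(C)[Si](C)(C)OC[C@@]1(C)[C@@H](CCC=O)C(=C)CCC12OCCO2 | intermediate
20 | 5α-(2-carboxyethyl) ketal | CC(C)(C)[Si](C)(C)OC[C@@]1(C)[C@@H](CCC(=O)O)C(=C)CCC12OCCO2 | intermediate
21 | (trimethylsilyl)diazomethane | C[Si](C)(C)C=[N+]=[N-] | starting material
22 | isobutyl carbonic mixed anhydride of 20 (not isolated) | CC(C)(C)[Si](C)(C)OC[C@@]1(C)[C@@H](CCC(=O)OC(=O)OCC(C)C)C(=C)CCC12OCCO2 | intermediate
23 | diazoketone: 5α-(4-diazo-3-oxobutyl) ketal | CC(C)(C)[Si](C)(C)OC[C@@]1(C)[C@@H](CCC(=O)C=[N+]=[N-])C(=C)CCC12OCCO2 | intermediate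
24 | tricyclic cyclopropyl ketone (C9–C10–C20 ring, C8 ketone) | CC(C)(C)[Si](C)(C)OC[C@@]1(C)[C@H]2CCC(=O)[C@H]3C[C@@]23CCC14OCCO4 | intermediate
25 | C8/C9 lithium enolate with C10 methyl (not isolated) | CC(C)(C)[Si](C)(C)OC[C@@]1(C)[C@H]2CCC(O[Li])=C[C@]2(C)CCC13OCCO3 | intermediate
26 | 9β-allyl-10-methyl-8-ketone | CC(C)(C)[Si](C)(C)OC[C@@]1(C)[C@H]2CCC(=O)[C@H](CC=C)[C@]2(C)CCC13OCCO3 | intermediate
27 | 9α-allyl-10-methyl-8-ketone | CC(C)(C)[Si](C)(C)OC[C@@]1(C)[C@H]2CCC(=O)[C@@H](CC=C)[C@]2(C)CCC13OCCO3 | intermediate
28 | C7/C8 potassium enolate of 27 (not isolated) | CC(C)(C)[Si](C)(C)OC[C@@]1(C)[C@H]2CC=C(O[K])[C@@H](CC=C)[C@]2(C)CCC13OCCO3 | intermediate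
29 | C8 enol triflate (C7=C8) | CC(C)(C)[Si](C)(C)OC[C@@]1(C)[C@H]2CC=C(OS(=O)(=O)C(F)(F)F)[C@@H](CC=C)[C@]2(C)CCC13OCCO3 | intermediate
30 | 9α-allyl-8-methyl-Δ7 decalin | CC(C)(C)[Si](C)(C)OC[C@@]1(C)[C@H]2CC=C(C)[C@@H](CC=C)[C@]2(C)CCC13OCCO3 | intermediate
31 | B-alkyl-9-BBN adduct of 30 at C13 (not isolated) | CC(C)(C)[Si](C)(C)OC[C@@]1(C)[C@H]2CC=C(C)[C@@H](CCCB3C4CCCC3CCC4)[C@]2(C)CCC13OCCO3 | intermediate
32 | 9α-(3-hydroxypropyl) compound | CC(C)(C)[Si](C)(C)OC[C@@]1(C)[C@H]2CC=C(C)[C@@H](CCCO)[C@]2(C)CCC13OCCO3 | intermediate
33 | C13 aldehyde | CC(C)(C)[Si](C)(C)OC[C@@]1(C)[C@H]2CC=C(C)[C@@H](CCC=O)[C@]2(C)CCC13OCCO3 | intermediate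
34 | terminal alkyne (9α-but-3-ynyl) | CC(C)(C)[Si](C)(C)OC[C@@]1(C)[C@H]2CC=C(C)[C@@H](CCC#C)[C@]2(C)CCC13OCCO3 | intermediate
35 | 19-hydroxy-3-ketone alkyne | OC[C@@]1(C)[C@H]2CC=C(C)[C@@H](CCC#C)[C@]2(C)CCC1=O | intermediate
36 | 3β,19-diol alkyne | OC[C@@]1(C)[C@H]2CC=C(C)[C@@H](CCC#C)[C@]2(C)CC[C@@H]1O | intermediate
37 | (E)-alkenyldimethylalane with both hydroxyls as dimethylaluminium alkoxides (not isolated) | C[Al](C)OC[C@@]1(C)[C@H]2CC=C(C)[C@@H](CC/C(C)=C/[Al](C)C)[C@]2(C)CC[C@@H]1O[Al](C)C | intermediate
38 | (3S,4R,5S,9R,10S,13E)-3,19-dihydroxylabda-7,13-dien-15-oic acid | OC[C@@]1(C)[C@H]2CC=C(C)[C@@H](CC/C(C)=C/C(=O)O)[C@]2(C)CC[C@@H]1O | intermediate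
39 | (3S,4R,5S,9R,10S,13E)-19-acetoxy-3-hydroxylabda-7,13-dien-15-oic acid | CC(=O)OC[C@@]1(C)[C@H]2CC=C(C)[C@@H](CC/C(C)=C/C(=O)O)[C@]2(C)CC[C@@H]1O | target

## Step count and least certain steps

Total steps: 25. Longest linear sequence: 25 (the route is linear; 7, 8 and 21 are purchased).

Step 14 (key step). The most likely failures are insertion of the carbenoid into the tertiary allylic C5–H bond, carbene dimerisation, and residual addition through the chair with an axial arm, which would give the cis-fused isomer. The fallback gives up carbene delivery and sets C10 by a hydroxyl-directed cyclopropanation. It sets out from 20 and returns at 24. MeLi would convert 20 into the methyl ketone F1, and ozonolysis of the exocyclic alkene would give the 1,5-diketone F2. Aldol condensation (KOH, MeOH) would close ring B to the enone F3, in which the ketal still favours the equatorial C5–C6 bond. 1,2-Reduction with LiBH(s-Bu)3 from the equatorial direction would give the pseudoaxial 8α-allylic alcohol F4. The Simmons–Smith reaction (Et2Zn, CH2I2), directed by that hydroxyl, would deliver C20 to the α face to give the cyclopropyl carbinol F5, and Dess–Martin oxidation would give 24.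

Step 5. Facial selectivity in the enolate allylation may be poor, giving the C5 epimer, and C-allylation of the hindered magnesium enolate may be slow. The fallback replaces kinetic control by a thermodynamic funnel. It sets out from 10 (as the epimer mixture) and returns at 13. Tamao oxidation (KF, KHCO3, H2O2) would give the γ-hydroxy ketone F6. Warm acidic methanol (camphorsulfonic acid, HC(OMe)3) would remove the triethylsilyl group and close the bridged methyl ketal F7 between O19 and C10. In F7 the chair is locked with C19 axial, and only the epimer with equatorial allyl avoids a 1,3-diaxial contact with O3, so equilibration through the enol ether should converge on it. Mild aqueous acid would reopen F7 to the keto diol F8. Methylenation of F8 with the Takai–Lombardo reagent (Zn, CH2Br2, TiCl4, THF/CH2Cl2), which is not basic and tolerates free hydroxyl groups, would give 13.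

Step 11. The hydroboration may lose chemoselectivity and attack the exocyclic methylene as well. The fallback uses olefin class instead of reagent bulk. It sets out from 16 and returns at 20 by way of 19. Cross-metathesis of 16 with vinylboronic acid pinacol ester (second-generation Grubbs catalyst) should engage only the monosubstituted alkene and give the alkenylboronate F9. Oxidation with NaBO3 would give aldehyde 19, and NaClO2 oxidation would give 20.

Step 15. Proton transfer between the product ketone and the enolate may lead to allylation at C7 or to double allylation, and some O-allylation is possible. The fallback separates enolate trapping from C–C bond formation. It sets out from 24 and returns at 26. The enolate 25 would be trapped on oxygen with allyl chloroformate to give the allyl enol carbonate F10. Pd(PPh3)4 (zerovalent palladium) would then effect decarboxylative allylation at C9 only, and the C9 epimers would be equilibrated as in step 16.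

Step 24. Carboxylation of the alanate may be incomplete in the presence of the aluminium alkoxides, and protodealumination may compete. The fallback introduces C15 by carbonylation. It sets out from 36 and returns at 38. The alkenylalane 37 would be quenched with I2 to give the (E)-alkenyl iodide F11, and hydroxycarbonylation (Pd(OAc)2, PPh3, CO, H2O, K2CO3, DMF) would give 38 with retention of geometry.

## Further compounds

F1 | step 14 | 5α-(3-oxobutyl) ketal (methyl ketone from 20) | CC(C)(C)[Si](C)(C)OC[C@@]1(C)[C@@H](CCC(C)=O)C(=C)CCC12OCCO2
F2 | step 14 | 1,5-diketone (C10 ketone, C8 methyl ketone) | CC(C)(C)[Si](C)(C)OC[C@@]1(C)[C@@H](CCC(C)=O)C(=O)CCC12OCCO2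
F3 | step 14 | ring B enone (C8 ketone, C9=C10) | CC(C)(C)[Si](C)(C)OC[C@@]1(C)[C@H]2CCC(=O)C=C2CCC13OCCO3
F4 | step 14 | 8α-allylic alcohol | CC(C)(C)[Si](C)(C)OC[C@@]1(C)[C@H]2CC[C@@H](O)C=C2CCC13OCCO3
F5 | step 14 | 8α-hydroxy cyclopropane (C20 α) | CC(C)(C)[Si](C)(C)OC[C@@]1(C)[C@H]2CC[C@@H](O)[C@H]3C[C@@]23CCC14OCCO4
F6 | step 5 | 19-hydroxy-3β-(triethylsilyloxy)-10-ketone | OC[C@@]1(C)[C@@H](CC=C)C(=O)CC[C@@H]1O[Si](CC)(CC)CC
F7 | step 5 | bridged methyl ketal between O19 and C10 with free 3β-hydroxyl | C1O[C@@]2(OC)CC[C@H](O)[C@]1(C)[C@H]2CC=C
F8 | step 5 | 3β,19-dihydroxy-10-ketone | OC[C@@]1(C)[C@@H](CC=C)C(=O)CC[C@@H]1O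
F9 | step 11 | (E)-alkenylboronic acid pinacol ester from 16 | CC(C)(C)[Si](C)(C)OC[C@@]1(C)[C@@H](C/C=C/B3OC(C)(C)C(C)(C)O3)C(=C)CCC12OCCO2
F10 | step 15 | allyl enol carbonate at C8 (C8=C9) | CC(C)(C)[Si](C)(C)OC[C@@]1(C)[C@H]2CCC(OC(=O)OCC=C)=C[C@]2(C)CCC13OCCO3
F11 | step 24 | (E)-alkenyl iodide at C14 (3β,19-diol) | OC[C@@]1(C)[C@H]2CC=C(C)[C@@H](CC/C(C)=C/I)[C@]2(C)CC[C@@H]1O
A1 | alternative 1 | trans-fused 7-(tert-butyldimethylsilyloxy)octalin C11 aldehyde with 3,19-acetonide | CC1(C)OC[C@@]2(C)[C@H]3C=C(O[Si](C)(C)C(C)(C)C)[C@@H](C)[C@@H](C=O)[C@]3(C)CC[C@H]2O1
A2 | alternative 1 | acyclic silyloxydiene enal with the 3,19-acetonide | CC1(C)OC[C@@](C)(/C=C/C(O[Si](C)(C)C(C)(C)C)=C/C)[C@@H](CC/C(C)=C/C=O)O1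
A3 | alternative 2 | 4-carbomethoxy-10-methyl cross-conjugated dienone with ring B | COC(=O)C1=C2CC=C(C)[C@@H](CO[Si](C)(C)C(C)(C)C)[C@]2(C)C=CC1=O
A4 | alternative 2 | racemic salicylate with the C9 allylic methyl carbonate | COC(=O)c1c(O)ccc(C)c1C/C=C(/C)C(OC(=O)OC)CO[Si](C)(C)C(C)(C)C
A5 | alternative 3 | ring A cyclohexene with C10 formyl and C5 but-2-ynyl groups | COC(=O)[C@@H]1[C@@H](CC#CC)[C@](C)(C=O)CC=C1O[Si](C)(C)C(C)(C)C
A6 | alternative 3 | methyl (Z)-3-(tert-butyldimethylsilyloxy)penta-2,4-dienoate | C=C/C(O[Si](C)(C)C(C)(C)C)=C/C(=O)OC
A7 | alternative 3 | (E)-2-methylhept-2-en-5-ynal | CC#CC/C=C(\C)C=O
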